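## Structural features

The target 24 is built from three oxygenated benzene units. Its core is a 2,3-dihydrobenzofuran (benzene ring A fused to the dihydrofuran ring) carrying a 4-hydroxy-3-methoxyphenyl group (ring B) at C2, a hydroxymethyl group at C3 and a methoxy group at C7. C5 of this core is bonded directly to C2′ of a 7′-methoxybenzofuran that bears a 3-hydroxypropyl chain at C5′. The only stereocentres are the neighbouring C2 (S) and C3 (R), with their substituents trans on the five-membered ring. The C2–O1 bond is a para-hydroxybenzyl aryl ether: base can expel the ring-A phenoxide through a quinone methide, acid can ionise it, and the free guaiacyl phenol is easily oxidised. The real difficulty is absolute control of the C2/C3 pair, together with a regiodefined union of ring A with the benzofuran. The key step uses the fact that C2 is attached to ring B para to its hydroxyl, so C2 can become the exocyclic carbon of a para-quinone methide. The ring-A oxygen that becomes O1 sits ortho to the carbon bearing C3, placed for a five-membered closure onto that carbon, and C3 (no acidifying group) can be set beforehand and relay its configuration to C2.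

## Logic of the disconnections

24 ⇒ 23. The two oxygen–silicon bonds are cut last. The guaiacyl hydroxyl is what makes C2–O1 labile to base and oxidants, so it stays masked until the end. The forward step must be a buffered fluoride cleavage so the liberated phenoxide does not reopen the ring.

23 ⇒ 19 + 21 (through 22). The benzofuran is opened at O1′–C2′ and at C3′–C3a′, so C2′ and C3′ become an ethynyl group on C5 of ring A. This divides the molecule into two halves of similar size at its only junction without stereochemistry. The positions of iodine and hydroxyl in 21 fix the substitution pattern of the new ring. The forward step must couple an electron-rich iodophenol and then close 22 in the 5-endo-dig mode.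

21 ⇒ 20. The carbon–iodine bond is cut; the phenoxide directs the halogen to its free ortho position. This branch costs one step.

19 ⇒ 18 ⇒ 17 ⇒ 16 ⇒ 15. The terminal alkyne carbon is removed (one-carbon homologation of an aldehyde), the aldehyde is traced through the benzylic alcohol to the ester, and the two silyl ethers are cut. The ester is kept this far because it is the deactivating group the ring closure needs. Both hydroxyls of 15 are silylated in one operation because only after ring closure is the free ring-B phenol a liability (oxidation in step 12, base in steps 13 and 15). The silyl groups must survive carbonate in methanol, hence triisopropylsilyl.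

15 ⇒ 13 (through 14). The O1–C2 bond is cut. The heterocycle and the C2 stereocentre disappear, leaving an acyclic 1,2-diarylpropanol with one stereocentre. The forward step must oxidise only the ring-B phenol and close the ring trans. The primary alcohol is left unprotected, because its attack on the methide carbon would need a four-membered ring; this saves a separate silylation before the ring closure.

13 ⇒ 12 ⇒ 11. Two oxygen–benzyl bonds are cut and the CH2OH is traced to CO2H. The ring-A phenol must be masked from the arylacetic acid stage onward (a free ortho-hydroxyl would lactonise), and benzyl on both phenols lets one hydrogenolysis uncover them together. The reduction must distinguish the acid from the methyl ester.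

11 ⇒ 10. The two carbon–hydrogen bonds across the former alkene are cut. The stereocentre is reduced to a question of alkene geometry plus a carboxylate-directed asymmetric hydrogenation. The demand is high enantioface selectivity on an α-aryl cinnamic acid whose α-aryl ring has two ortho substituents.

10 ⇒ 8 + 9. The C=C bond is cut (condensation of an arylacetic acid with an aromatic aldehyde). This gives two simple benzenoid pieces, one of them bought. The forward step must give the E isomer.

8 ⇒ 6 ⇒ 5 ⇒ 3 ⇒ 1 + 2. The acid is traced to an allyl group (oxidative cleavage through 7), the benzyl ether is cut, the aryl–allyl bond is traced to an aromatic Claisen rearrangement through 4, and the allyl ether is cut. The 1,2,3,5-pattern of ring A follows from 1, whose methoxy group blocks one ortho position. The oxidative cleavage must spare the arene and the benzyl ether.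

## Other disconnections considered

Alternative 1: The cut is in the benzenoid ring of the benzofuran, with C7–C7a as the ring-closing bond. Carbons C4–C7 are built onto a furan already attached to ring A.
- **Forward step:** furan aldehyde A1 would undergo Stobbe condensation with a succinic diester to half-ester A2. Ac2O/NaOAc would convert the CH2CO2H arm into a mixed anhydride that acylates the free furan α-carbon; enol acetylation would aromatise the ring to acetoxybenzofuran ester A3.
- **In favour:** the oxygen at C7 and the carbon substituent at C5 are placed by construction. The furan α-position is its most nucleophilic site. No transition metal and no alkyne are needed; on these points the alternative is the equal of the chosen plan (regiochemical certainty) or better (no Pd/Cu step, no diazo reagent).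
- **Against:** it solves the easier half of the problem. A1 already contains the complete dihydrobenzofuran with both stereocentres, so steps 1–9 or an equivalent are still needed, plus attachment of the furan at C5. After A3 the C5 ester must be extended by two carbons and reduced, the C7 acetate exchanged for a methyl ether, and the benzyl and silyl groups removed. Only the E isomer of A2 can cyclise, and an advanced chiral intermediate is exposed to alkoxide and to hot anhydride.
- **Comparison:** structurally the two plans differ in which benzofuran ring is made last (carbocycle there, furan here). Mechanistically it is an electrophilic acylation against a metal-catalysed coupling and cycloisomerisation. In step economy the chosen plan is clearly ahead: seven operations from 15 to 24 (branch step included) against about a dozen after A1.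

Alternative 2: The cut is C3–C3a, read as a ring contraction of flavanone A4.
- **Forward step:** PhI(OAc)2 (a reagent of trivalent iodine) with H2SO4 in trimethyl orthoformate would convert A4 into its dimethyl ketal iodinated at C3. The ring-A carbon would migrate from C4 to C3 as iodobenzene leaves, giving the trans methyl ester A5.
- **In favour:** one step gives a trans-2-aryl-dihydrobenzofuran with C3 at the ester level (one reduction from CH2OH). The bromine at C5 would allow direct cross-coupling with a preformed 2-metalated benzofuran. The sulfonate makes ring B a poor migrating and oxidisable group. The overall count could be near ten operations, so in step economy this alternative is the better plan. It is also better in not requiring selective oxidation of one phenol beside another.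
- **Against:** all absolute configuration rests on C2 of A4. An enantiopure flavanone is not trivial to obtain, and flavanones can racemise by reversible opening of the pyranone ring under acid or base, while the contraction runs in strong acid. Dehydrogenation to the flavone and a competing shift of ring B are known side paths. The sulfonate must later be removed from a base-sensitive phenylcoumaran.
- **Comparison:** the logic is the mirror image of the chosen plan. There C2 is set first and controls an epimerisable C3; here a non-epimerisable C3 is set first and controls C2. Mechanistically it is a cationic 1,2-aryl shift against a conjugate addition to a quinone methide. The descriptors of A5 are (2S,3S); reduction of the ester changes the label at C3 to R without changing the geometry.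

Alternative 3: Both ring bonds, C3–C3a and O1–C2, are cut at once between feruloyl imide A6 (auxiliary of whichever handedness favours the configuration needed for 24) and benzofuran phenol A7.
- **Forward step:** horseradish peroxidase with H2O2 would oxidise both phenols to phenoxyl radicals. C8 of the A6 radical (the carbon next to the carbonyl) would couple with the ring carbon ortho to the oxygen of the A7 radical. After rearomatisation the phenol would add to the quinone methide to give imide A8, and reductive removal of the auxiliary would lead to 24.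
- **In favour:** it is the shortest and most convergent plan, perhaps six or seven operations in all; in step economy it is clearly the better one. The whole skeleton, benzofuran included, is assembled in one mild aqueous step without protecting groups. The ring-closing half is the same quinone methide capture as in the chosen key step, so the trans relationship is secured in the same way and the two plans are equal there.
- **Against:** two different radicals are formed. The A6 radical can dimerise in several modes and the A7 radical can couple through oxygen or carbon, so the cross 8–5 product would be one component of a mixture. The oxazolidinone is not held in a chelate in aqueous buffer, so shielding of one face of C8 should be loose and the selectivity at C3 modest. The products are phenols and can be oxidised further.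
- **Comparison:** the chosen plan gives up length for control: one phenol is oxidised by two electrons in a molecule that already holds C3 in one configuration, instead of a radical–radical coupling deciding site and face together. By the sequence rules A8 is (2S,3S), not (2S,3R), because the acyl carbon outranks C2 at C3; its geometry is that of 24.

Key step: step 9

Assumption (chemistry): the bisphospholane ligand in step 6 is defined as the antipode that delivers the (R) acid 11; the first run shows which one that is.

## Route

Step 1
Reactants: 1 methyl vanillate (methyl 4-hydroxy-3-methoxybenzoate); 2 allyl bromide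
Product: 3 methyl 4-(allyloxy)-3-methoxybenzoate
Conditions: K2CO3, acetone, reflux
Reagents that add atoms: none
Why: Williamson ether synthesis: the phenoxide displaces bromide from the allylic halide (SN2) and the ester is inert to carbonate in acetone.

Step 2
Reactants: 3 methyl 4-(allyloxy)-3-methoxybenzoate
Product: 5 methyl 3-allyl-4-hydroxy-5-methoxybenzoate, via dienone 4 (not isolated)
Conditions: PhNEt2, 200 °C
Reagents that add atoms: none
Why: Aromatic Claisen rearrangement: the [3,3]-sigmatropic shift can only reach the free ortho carbon (the other is blocked by OMe) and dienone 4 tautomerises to the phenol.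

Step 3
Reactants: 5 methyl 3-allyl-4-hydroxy-5-methoxybenzoate
Product: 6 methyl 3-allyl-4-(benzyloxy)-5-methoxybenzoate
Conditions: BnBr, K2CO3, DMF, 60 °C
Reagents that add atoms: benzyl bromide, BrCc1ccccc1
Why: Williamson benzylation; a free ortho-hydroxyl would lactonise the arylacetic acid of step 4 to a benzofuranone and derail the Perkin step, and this benzyl ether leaves together with the ring-B benzyl ether in step 8.

Step 4
Reactants: 6 methyl 3-allyl-4-(benzyloxy)-5-methoxybenzoate
Product: 8 [2-(benzyloxy)-3-methoxy-5-(methoxycarbonyl)phenyl]acetic acid, via arylacetaldehyde 7 (not isolated)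
Conditions: O3, MeCN/H2O (9:1), 0 °C; then aq. NaClO2, 0 °C → rt; NaHSO3
Reagents that add atoms: ozone, [O-][O+]=O; water, O; sodium chlorite, [Na+].[O-]Cl=O
Why: Ozonolysis in aqueous acetonitrile gives aldehyde 7 directly because water intercepts the carbonyl oxide, and chlorite oxidises it to the acid in the same flask (Pinnick-type oxidation), the hydrogen peroxide from the first stage scavenging hypochlorite; the terminal alkene reacts with ozone much faster than the ester-deactivated arene or the benzyl ether.

Step 5
Reactants: 8 [2-(benzyloxy)-3-methoxy-5-(methoxycarbonyl)phenyl]acetic acid; 9 4-(benzyloxy)-3-methoxybenzaldehyde (O-benzylvanillin)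
Product: 10 (2E)-2-[2-(benzyloxy)-3-methoxy-5-(methoxycarbonyl)phenyl]-3-[4-(benzyloxy)-3-methoxyphenyl]prop-2-enoic acid
Conditions: Ac2O, Et3N, 110 °C; then H2O, 90 °C; aq. HCl
Reagents that add atoms: none
Why: Perkin condensation: the enolate of the mixed anhydride of the arylacetic acid adds to the aldehyde and loss of acetate gives the α-aryl cinnamic acid, mainly the E isomer with the two aryl groups cis, which is purified by crystallisation.

Step 6
Reactants: 10 (2E)-2,3-diarylprop-2-enoic acid
Product: 11 (2R)-2-[2-(benzyloxy)-3-methoxy-5-(methoxycarbonyl)phenyl]-3-[4-(benzyloxy)-3-methoxyphenyl]propanoic acid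
Conditions: Co(acac)2 (2 mol %), Ph-BPE (2.2 mol %, enantiomer giving the (2R) acid), Zn (20 mol %), H2 (40 bar), i-PrOH, 50 °C
Reagents that add atoms: none
Why: Carboxylate-directed asymmetric hydrogenation of an α-aryl cinnamic acid: the carboxylate binds cobalt and holds the alkene in the chiral pocket of the bisphospholane, so hydrogen is delivered to one enantioface and the stereocentre (the later C3) is set as R; benzyl ethers, ester and arenes are untouched, and the acid can be enriched further by crystallisation as an amine salt.

Step 7
Reactants: 11 (2R)-2,3-diarylpropanoic acid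
Product: 12 methyl 4-(benzyloxy)-3-[(2R)-1-[4-(benzyloxy)-3-methoxyphenyl]-3-hydroxypropan-2-yl]-5-methoxybenzoate
Conditions: BH3·THF, THF, 0 °C → rt; MeOH
Reagents that add atoms: none
Why: Borane reduces a carboxylic acid through its acyloxyborane far faster than an ester, so CH2OH is formed while the methyl benzoate stays; no base is present, so the α-aryl stereocentre cannot epimerise.

Step 8
Reactants: 12 methyl 4-(benzyloxy)-3-[(2R)-1-[4-(benzyloxy)-3-methoxyphenyl]-3-hydroxypropan-2-yl]-5-methoxybenzoate
Product: 13 methyl 4-hydroxy-3-[(2R)-1-hydroxy-3-(4-hydroxy-3-methoxyphenyl)propan-2-yl]-5-methoxybenzoate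
Conditions: H2 (1 atm), Pd/C (10 wt %), EtOAc/MeOH, rt
Reagents that add atoms: none
Why: Catalytic hydrogenolysis cleaves both benzyl aryl ethers in one operation; nothing else in the molecule is reducible under these conditions.

Step 9
Reactants: 13 methyl 4-hydroxy-3-[(2R)-1-hydroxy-3-(4-hydroxy-3-methoxyphenyl)propan-2-yl]-5-methoxybenzoate
Product: 15 methyl (2S,3R)-2-(4-hydroxy-3-methoxyphenyl)-3-(hydroxymethyl)-7-methoxy-2,3-dihydro-1-benzofuran-5-carboxylate, via para-quinone methide 14 (not isolated)
Conditions: Ag2O (1.2 equiv), CH2Cl2/acetone (4:1), rt, dark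
Reagents that add atoms: none
Why: Ag2O takes two electrons and two protons from the electron-rich 4-alkyl-2-methoxyphenol of ring B (phenoxyl radical, then loss of the benzylic hydrogen) to give para-quinone methide 14, while the ring-A phenol, para to the ester, has a higher oxidation potential and is left alone. The ring-A hydroxyl then adds to the exocyclic methide carbon in a 1,6-conjugate addition that forms O1–C2 and rearomatises ring B with its hydroxyl free. The closest known reaction type is the Ag2O (or DDQ) oxidation of 4-alkylguaiacols to para-quinone methides and the phenol addition that closes the ring in oxidative 8–5 coupling of coniferyl-type phenols, where the same CH2OH group stands free on the neighbouring carbon. The one ring is closed in the 5-exo-trig mode (the oxygen attacks the exocyclic terminus and the other alkene carbon stays outside the new ring). The new stereocentre C2 is controlled by C3 from step 6: in the envelope-like transition state the aryl group avoids the CH2OH group, and because the addition can revert through 14 the trans (2S,3R) isomer is also the thermodynamic outcome. Three selectivities are needed: between the two phenols (secured by the ester), between the phenolic and the primary hydroxyl as nucleophile (the latter would have to form an oxetane), and against further oxidation of 15 or tautomerisation of 14 to a stilbene (secured by little more than one equivalent of oxidant at room temperature and by fast intramolecular capture).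

Step 10
Reactants: 15 methyl (2S,3R)-2-(4-hydroxy-3-methoxyphenyl)-3-(hydroxymethyl)-7-methoxy-2,3-dihydro-1-benzofuran-5-carboxylate
Product: 16 methyl (2S,3R)-7-methoxy-2-{3-methoxy-4-[(triisopropylsilyl)oxy]phenyl}-3-{[(triisopropylsilyl)oxy]methyl}-2,3-dihydro-1-benzofuran-5-carboxylate
Conditions: TIPSCl (2.6 equiv), imidazole, DMAP (cat.), DMF, rt
Reagents that add atoms: triisopropylsilyl chloride, CC(C)[Si](Cl)(C(C)C)C(C)C
Why: Imidazole-promoted silylation of both hydroxyls; masking the guaiacyl OH removes the handle by which base could reopen C2–O1 through a quinone methide and by which MnO2 could oxidise ring B, and the triisopropylsilyl aryl ether withstands carbonate in methanol better than smaller silyl groups.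

Step 11
Reactants: 16 bis-silyl ester
Product: 17 [(2S,3R)-7-methoxy-2-{3-methoxy-4-[(triisopropylsilyl)oxy]phenyl}-3-{[(triisopropylsilyl)oxy]methyl}-2,3-dihydro-1-benzofuran-5-yl]methanol
Conditions: DIBAL-H (2.5 equiv), CH2Cl2, −78 → 0 °C; aq. KNaC4H4O6 (potassium sodium tartrate)
Reagents that add atoms: none
Why: Hydride reduction of the aryl methyl ester to the benzylic alcohol; silyl ethers and the dihydrofuran are inert to the aluminium hydride at low temperature.

Step 12
Reactants: 17 benzylic alcohol
Product: 18 (2S,3R)-7-methoxy-2-{3-methoxy-4-[(triisopropylsilyl)oxy]phenyl}-3-{[(triisopropylsilyl)oxy]methyl}-2,3-dihydro-1-benzofuran-5-carbaldehyde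
Conditions: MnO2 (activated, 15 equiv), CH2Cl2, rt
Reagents that add atoms: none
Why: Activated MnO2 oxidises benzylic alcohols selectively to aldehydes without over-oxidation; with the phenol silylated no other oxidisable group is exposed.

Step 13
Reactants: 18 aldehyde
Product: 19 (2S,3R)-5-ethynyl-7-methoxy-2-{3-methoxy-4-[(triisopropylsilyl)oxy]phenyl}-3-{[(triisopropylsilyl)oxy]methyl}-2,3-dihydro-1-benzofuran
Conditions: dimethyl (1-diazo-2-oxopropyl)phosphonate, K2CO3, MeOH/THF, 0 °C → rt
Reagents that add atoms: dimethyl (1-diazo-2-oxopropyl)phosphonate (Ohira–Bestmann reagent), COP(=O)(OC)C(=[N+]=[N-])C(C)=O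
Why: Seyferth–Gilbert homologation with the Ohira–Bestmann reagent: methoxide deacetylates the reagent, the diazophosphonate anion olefinates the non-enolisable aryl aldehyde, and loss of N2 with 1,2-hydrogen shift gives the terminal alkyne; no stereocentre is acidic under these conditions.

Step 14
Reactants: 20 4-(3-hydroxypropyl)-2-methoxyphenol (dihydroconiferyl alcohol)
Product: 21 4-(3-hydroxypropyl)-2-iodo-6-methoxyphenol
Conditions: I2, NaHCO3, THF/H2O, 0 °C → rt
Reagents that add atoms: iodine, [I][I]
Why: Electrophilic aromatic iodination of the phenoxide, which directs the halogen to its only free ortho position (para is occupied by the side chain); the primary alcohol does not react.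

Step 15
Reactants: 19 aryl alkyne; 21 4-(3-hydroxypropyl)-2-iodo-6-methoxyphenol
Product: 23 3-{7-methoxy-2-[(2S,3R)-7-methoxy-2-{3-methoxy-4-[(triisopropylsilyl)oxy]phenyl}-3-{[(triisopropylsilyl)oxy]methyl}-2,3-dihydro-1-benzofuran-5-yl]-1-benzofuran-5-yl}propan-1-ol, via ortho-alkynylphenol 22 (not isolated)
Conditions: PdCl2(PPh3)2 (5 mol %), CuI (10 mol %), Et3N, DMF, rt → 70 °C, Ar
Reagents that add atoms: none
Why: Sonogashira coupling of the terminal alkyne with the ortho-iodophenol gives 22, whose phenol adds across the metal-activated alkyne in a 5-endo-dig cyclisation on warming (the established one-flask route from ortho-iodophenols to 2-arylbenzofurans); the substitution pattern of the new ring follows from the positions of iodine and hydroxyl in 21.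

Step 16
Reactants: 23 bis-silyl ether of the target
Product: 24 4-[(2S,3R)-3-(hydroxymethyl)-5-[5-(3-hydroxypropyl)-7-methoxy-1-benzofuran-2-yl]-7-methoxy-2,3-dihydro-1-benzofuran-2-yl]-2-methoxyphenol
Conditions: TBAF, AcOH, THF, 0 °C → rt
Reagents that add atoms: none
Why: Fluoride cleaves the aryl and the alkyl silyl ether (strong Si–F bond); acetic acid buffers the liberated phenoxide so that the para-hydroxybenzyl ether C2–O1 is not opened and C2/C3 stay (2S,3R).

## Compound list

1 | methyl vanillate (methyl 4-hydroxy-3-methoxybenzoate) | COC(=O)c1ccc(O)c(OC)c1 | starting material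
2 | allyl bromide | C=CCBr | starting material
3 | methyl 4-(allyloxy)-3-methoxybenzoate | COC(=O)c1ccc(OCC=C)c(OC)c1 | intermediate
4 | methyl 5-methoxy-4-oxo-3-(prop-2-en-1-yl)cyclohexa-1,5-diene-1-carboxylate (Claisen dienone, racemic) | COC(=O)C1=CC(CC=C)C(=O)C(OC)=C1 | intermediate
5 | methyl 3-allyl-4-hydroxy-5-methoxybenzoate | COC(=O)c1cc(CC=C)c(O)c(OC)c1 | intermediate
6 | methyl 3-allyl-4-(benzyloxy)-5-methoxybenzoate | COC(=O)c1cc(CC=C)c(OCc2ccccc2)c(OC)c1 | intermediate
7 | methyl 4-(benzyloxy)-3-methoxy-5-(2-oxoethyl)benzoate | COC(=O)c1cc(CC=O)c(OCc2ccccc2)c(OC)c1 | intermediate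
8 | [2-(benzyloxy)-3-methoxy-5-(methoxycarbonyl)phenyl]acetic acid | COC(=O)c1cc(CC(O)=O)c(OCc2ccccc2)c(OC)c1 | intermediate
9 | 4-(benzyloxy)-3-methoxybenzaldehyde | COc1cc(C=O)ccc1OCc1ccccc1 | starting material
10 | (2E)-2-[2-(benzyloxy)-3-methoxy-5-(methoxycarbonyl)phenyl]-3-[4-(benzyloxy)-3-methoxyphenyl]prop-2-enoic acid | COC(=O)c1cc(/C(C(O)=O)=C\c2ccc(OCc3ccccc3)c(OC)c2)c(OCc2ccccc2)c(OC)c1 | intermediate
11 | (2R)-2-[2-(benzyloxy)-3-methoxy-5-(methoxycarbonyl)phenyl]-3-[4-(benzyloxy)-3-methoxyphenyl]propanoic acid | COC(=O)c1cc([C@@H](Cc2ccc(OCc3ccccc3)c(OC)c2)C(O)=O)c(OCc2ccccc2)c(OC)c1 | intermediate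
12 | methyl 4-(benzyloxy)-3-[(2R)-1-[4-(benzyloxy)-3-methoxyphenyl]-3-hydroxypropan-2-yl]-5-methoxybenzoate | COC(=O)c1cc([C@@H](Cc2ccc(OCc3ccccc3)c(OC)c2)CO)c(OCc2ccccc2)c(OC)c1 | intermediate
13 | methyl 4-hydroxy-3-[(2R)-1-hydroxy-3-(4-hydroxy-3-methoxyphenyl)propan-2-yl]-5-methoxybenzoate | COC(=O)c1cc(OC)c(O)c([C@@H](Cc2ccc(O)c(OC)c2)CO)c1 | intermediate
14 | methyl 4-hydroxy-3-[(2R)-1-hydroxy-3-(3-methoxy-4-oxocyclohexa-2,5-dien-1-ylidene)propan-2-yl]-5-methoxybenzoate (para-quinone methide) | COC(=O)c1cc(OC)c(O)c([C@@H](C=C2C=CC(=O)C(OC)=C2)CO)c1 | intermediate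
15 | methyl (2S,3R)-2-(4-hydroxy-3-methoxyphenyl)-3-(hydroxymethyl)-7-methoxy-2,3-dihydro-1-benzofuran-5-carboxylate | COc1cc([C@H]2Oc3c(OC)cc(C(=O)OC)cc3[C@@H]2CO)ccc1O | intermediate
16 | methyl (2S,3R)-7-methoxy-2-{3-methoxy-4-[(triisopropylsilyl)oxy]phenyl}-3-{[(triisopropylsilyl)oxy]methyl}-2,3-dihydro-1-benzofuran-5-carboxylate | COc1cc([C@H]2Oc3c(OC)cc(C(=O)OC)cc3[C@@H]2CO[Si](C(C)C)(C(C)C)C(C)C)ccc1O[Si](C(C)C)(C(C)C)C(C)C | intermediate
17 | [(2S,3R)-7-methoxy-2-{3-methoxy-4-[(triisopropylsilyl)oxy]phenyl}-3-{[(triisopropylsilyl)oxy]methyl}-2,3-dihydro-1-benzofuran-5-yl]methanol | COc1cc([C@H]2Oc3c(OC)cc(CO)cc3[C@@H]2CO[Si](C(C)C)(C(C)C)C(C)C)ccc1O[Si](C(C)C)(C(C)C)C(C)C | intermediate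
18 | (2S,3R)-7-methoxy-2-{3-methoxy-4-[(triisopropylsilyl)oxy]phenyl}-3-{[(triisopropylsilyl)oxy]methyl}-2,3-dihydro-1-benzofuran-5-carbaldehyde | COc1cc([C@H]2Oc3c(OC)cc(C=O)cc3[C@@H]2CO[Si](C(C)C)(C(C)C)C(C)C)ccc1O[Si](C(C)C)(C(C)C)C(C)C | intermediate
19 | (2S,3R)-5-ethynyl-7-methoxy-2-{3-methoxy-4-[(triisopropylsilyl)oxy]phenyl}-3-{[(triisopropylsilyl)oxy]methyl}-2,3-dihydro-1-benzofuran | COc1cc([C@H]2Oc3c(OC)cc(C#C)cc3[C@@H]2CO[Si](C(C)C)(C(C)C)C(C)C)ccc1O[Si](C(C)C)(C(C)C)C(C)C | intermediate
20 | 4-(3-hydroxypropyl)-2-methoxyphenol (dihydroconiferyl alcohol) | COc1cc(CCCO)ccc1O | starting material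
21 | 4-(3-hydroxypropyl)-2-iodo-6-methoxyphenol | COc1cc(CCCO)cc(I)c1O | intermediate
22 | 4-(3-hydroxypropyl)-2-methoxy-6-{[(2S,3R)-7-methoxy-2-{3-methoxy-4-[(triisopropylsilyl)oxy]phenyl}-3-{[(triisopropylsilyl)oxy]methyl}-2,3-dihydro-1-benzofuran-5-yl]ethynyl}phenol | COc1cc([C@H]2Oc3c(OC)cc(C#Cc4cc(CCCO)cc(OC)c4O)cc3[C@@H]2CO[Si](C(C)C)(C(C)C)C(C)C)ccc1O[Si](C(C)C)(C(C)C)C(C)C | intermediate
23 | 3-{7-methoxy-2-[(2S,3R)-7-methoxy-2-{3-methoxy-4-[(triisopropylsilyl)oxy]phenyl}-3-{[(triisopropylsilyl)oxy]methyl}-2,3-dihydro-1-benzofuran-5-yl]-1-benzofuran-5-yl}propan-1-ol | COc1cc([C@H]2Oc3c(OC)cc(-c4cc5cc(CCCO)cc(OC)c5o4)cc3[C@@H]2CO[Si](C(C)C)(C(C)C)C(C)C)ccc1O[Si](C(C)C)(C(C)C)C(C)C | intermediate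
24 | 4-[(2S,3R)-3-(hydroxymethyl)-5-[5-(3-hydroxypropyl)-7-methoxy-1-benzofuran-2-yl]-7-methoxy-2,3-dihydro-1-benzofuran-2-yl]-2-methoxyphenol | COc1cc([C@H]2Oc3c(OC)cc(-c4cc5cc(CCCO)cc(OC)c5o4)cc3[C@@H]2CO)ccc1O | target

## Step count and least certain steps

Total: 16 steps. Longest linear sequence: 15 steps (steps 1–13, 15 and 16); step 14 is a one-step branch.

**Step 9 (key step).**
- Risk: further oxidation of the newly formed guaiacyl coumaran by surplus oxidant; competing one-electron oxidation of the ester-bearing phenol followed by radical coupling; tautomerisation of the quinone methide to a stilbene with loss of the C3 stereocentre. All three stem from using an oxidant on a molecule that keeps oxidisable phenols before and after the desired event.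
- Fallback: a non-oxidative, dehydrative closure of the same O1–C2 bond, setting out from 8 and returning at 15. Acid 8 is activated as its mixed pivalic anhydride (PivCl, Et3N) and joined to (S)-4-benzyl-1,3-oxazolidin-2-one (LiCl) to give the (4S)-N-arylacetyl oxazolidinone F1. Its dibutylboron enolate (Bu2BOTf, i-Pr2NEt, CH2Cl2, −78 °C) adds to 9 in an Evans syn-aldol reaction to give the (2S,3S)-aldol imide F2, which fixes the future C3. NaBH4 in THF/H2O removes the auxiliary reductively without touching the benzoate and gives the (1S,2R)-1,3-diol F3. Hydrogenolysis (H2, Pd/C, EtOAc, stopped after two equivalents) frees both phenols to give the tetraol F4. Catalytic p-TsOH in CH2Cl2/THF ionises the para-hydroxybenzylic alcohol and the ring-A phenol closes onto the cation to give 15, trans for the same thermodynamic reason. The carbinol configuration is lost in the cation and does not matter.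

**Step 6.**
- Risk: weak enantioface discrimination or slow turnover, because the α-aryl ring with two ortho substituents is twisted out of the alkene plane and crowds the carboxylate-bound metal. The sense of induction also cannot be predicted with certainty.
- Fallback: auxiliary control in place of catalyst control, setting out from 8 and returning at 12 (replacing steps 5–7). Acid 8 is joined, as above but to (R)-4-benzyl-1,3-oxazolidin-2-one, to give the (4R)-imide F5. Its sodium enolate (NaN(SiMe3)2, THF, −78 °C) is alkylated (Evans alkylation) with 4-(benzyloxy)-3-methoxybenzyl bromide F6, made from commercial [4-(benzyloxy)-3-methoxyphenyl]methanol and PBr3. Attack on the face away from the auxiliary's benzyl group gives the (2R)-imide F7. NaBH4 in THF/H2O then releases 12. The (R) auxiliary is needed because the chelated Z-enolate is attacked anti to its 4-benzyl group and the aryl substituent occupies the place of methyl in the familiar propionimide case.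

**Step 15.**
- Risk: stalling at the coupled but uncyclised stage, since the iodophenol is electron-rich and its phenol weakly acidic; oxidative homocoupling of the alkyne on long heating with copper.
- Fallback: the coupling is run at room temperature only as far as 22, which is isolated. The furan ring is then closed in a separate cycloisomerisation with AuCl(PPh3)/AgOTf (2 mol %) in toluene at rt (π-acid activation of the alkyne, 5-endo-dig attack of the phenol), returning at 23. This makes no new compound (entry F0).

**Step 13.**
- Risk: loss of the aryl silyl ether by methoxide, followed by base-induced opening of C2–O1 through the quinone methide at the stage where the leaving phenoxide is para to an aldehyde.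
- Fallback: a carbonate-free homologation, setting out from 18 and returning at 19. Corey–Fuchs olefination (CBr4, PPh3, CH2Cl2, 0 °C) gives the 1,1-dibromoalkene F8. Treatment with n-BuLi (2.2 equiv, THF, −78 °C) and aqueous NH4Cl gives 19 by bromine–lithium exchange and rearrangement of the carbenoid.

**Step 4.**
- Risk: attack of ozone on the trioxygenated arene or on the benzylic C–H bonds of the benzyl ether if the endpoint is overshot.
- Fallback: osmium-catalysed cleavage in stages, setting out from 6 and returning at 8. Upjohn dihydroxylation (OsO4 cat., NMO, acetone/H2O) gives the diol F9. NaIO4 cleaves it to 7, which is oxidised without purification under Pinnick conditions (NaClO2, NaH2PO4, 2-methyl-2-butene, t-BuOH/H2O) to 8.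

## Further compounds

F1 | step 9 | (4S)-4-benzyl-3-{[2-(benzyloxy)-3-methoxy-5-(methoxycarbonyl)phenyl]acetyl}-1,3-oxazolidin-2-one | COC(=O)c1cc(CC(=O)N2C(=O)OC[C@@H]2Cc2ccccc2)c(OCc2ccccc2)c(OC)c1
F2 | step 9 | (4S)-4-benzyl-3-[(2S,3S)-2-[2-(benzyloxy)-3-methoxy-5-(methoxycarbonyl)phenyl]-3-[4-(benzyloxy)-3-methoxyphenyl]-3-hydroxypropanoyl]-1,3-oxazolidin-2-one | COC(=O)c1cc([C@@H]([C@H](O)c2ccc(OCc3ccccc3)c(OC)c2)C(=O)N2C(=O)OC[C@@H]2Cc2ccccc2)c(OCc2ccccc2)c(OC)c1
F3 | step 9 | methyl 4-(benzyloxy)-3-[(1S,2R)-1-[4-(benzyloxy)-3-methoxyphenyl]-1,3-dihydroxypropan-2-yl]-5-methoxybenzoate | COC(=O)c1cc([C@@H]([C@H](O)c2ccc(OCc3ccccc3)c(OC)c2)CO)c(OCc2ccccc2)c(OC)c1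
F4 | step 9 | methyl 3-[(1S,2R)-1,3-dihydroxy-1-(4-hydroxy-3-methoxyphenyl)propan-2-yl]-4-hydroxy-5-methoxybenzoate | COC(=O)c1cc([C@@H]([C@H](O)c2ccc(O)c(OC)c2)CO)c(O)c(OC)c1
F5 | step 6 | (4R)-4-benzyl-3-{[2-(benzyloxy)-3-methoxy-5-(methoxycarbonyl)phenyl]acetyl}-1,3-oxazolidin-2-one | COC(=O)c1cc(CC(=O)N2C(=O)OC[C@H]2Cc2ccccc2)c(OCc2ccccc2)c(OC)c1
F6 | step 6 | 4-(benzyloxy)-3-methoxybenzyl bromide | COc1cc(CBr)ccc1OCc1ccccc1
F7 | step 6 | (4R)-4-benzyl-3-[(2R)-2-[2-(benzyloxy)-3-methoxy-5-(methoxycarbonyl)phenyl]-3-[4-(benzyloxy)-3-methoxyphenyl]propanoyl]-1,3-oxazolidin-2-one | COC(=O)c1cc([C@@H](Cc2ccc(OCc3ccccc3)c(OC)c2)C(=O)N2C(=O)OC[C@H]2Cc2ccccc2)c(OCc2ccccc2)c(OC)c1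
F0 | step 15 | none | none
F8 | step 13 | (2S,3R)-5-(2,2-dibromoethenyl)-7-methoxy-2-{3-methoxy-4-[(triisopropylsilyl)oxy]phenyl}-3-{[(triisopropylsilyl)oxy]methyl}-2,3-dihydro-1-benzofuran | COc1cc([C@H]2Oc3c(OC)cc(C=C(Br)Br)cc3[C@@H]2CO[Si](C(C)C)(C(C)C)C(C)C)ccc1O[Si](C(C)C)(C(C)C)C(C)C
F9 | step 4 | methyl 4-(benzyloxy)-3-(2,3-dihydroxypropyl)-5-methoxybenzoate (racemic) | COC(=O)c1cc(CC(O)CO)c(OCc2ccccc2)c(OC)c1
A1 | alternative 1 | 5-[(2S,3R)-2-[4-(benzyloxy)-3-methoxyphenyl]-3-{[tert-butyl(dimethyl)silyl]oxymethyl}-7-methoxy-2,3-dihydro-1-benzofuran-5-yl]furan-3-carbaldehyde | COc1cc([C@H]2Oc3c(OC)cc(-c4cc(C=O)co4)cc3[C@@H]2CO[Si](C)(C)C(C)(C)C)ccc1OCc1ccccc1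
A2 | alternative 1 | (3E)-4-{5-[(2S,3R)-2-[4-(benzyloxy)-3-methoxyphenyl]-3-{[tert-butyl(dimethyl)silyl]oxymethyl}-7-methoxy-2,3-dihydro-1-benzofuran-5-yl]furan-3-yl}-3-(methoxycarbonyl)but-3-enoic acid | COc1cc([C@H]2Oc3c(OC)cc(-c4cc(/C=C(\CC(O)=O)C(=O)OC)co4)cc3[C@@H]2CO[Si](C)(C)C(C)(C)C)ccc1OCc1ccccc1
A3 | alternative 1 | methyl 7-acetoxy-2-[(2S,3R)-2-[4-(benzyloxy)-3-methoxyphenyl]-3-{[tert-butyl(dimethyl)silyl]oxymethyl}-7-methoxy-2,3-dihydro-1-benzofuran-5-yl]-1-benzofuran-5-carboxylate | COc1cc([C@H]2Oc3c(OC)cc(-c4cc5cc(C(=O)OC)cc(OC(C)=O)c5o4)cc3[C@@H]2CO[Si](C)(C)C(C)(C)C)ccc1OCc1ccccc1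
A4 | alternative 2 | (2S)-6-bromo-8-methoxy-2-[3-methoxy-4-(methylsulfonyloxy)phenyl]-2,3-dihydro-4H-chromen-4-one | COc1cc([C@@H]2CC(=O)c3cc(Br)cc(OC)c3O2)ccc1OS(C)(=O)=O
A5 | alternative 2 | methyl (2S,3S)-5-bromo-7-methoxy-2-[3-methoxy-4-(methylsulfonyloxy)phenyl]-2,3-dihydro-1-benzofuran-3-carboxylate | COc1cc([C@H]2Oc3c(OC)cc(Br)cc3[C@@H]2C(=O)OC)ccc1OS(C)(=O)=O
A6 | alternative 3 | 4-benzyl-3-[(2E)-3-(4-hydroxy-3-methoxyphenyl)prop-2-enoyl]-1,3-oxazolidin-2-one (one enantiomer; auxiliary stereocentre left unspecified in the SMILES of A6 and A8) | COc1cc(/C=C/C(=O)N2C(=O)OCC2Cc3ccccc3)ccc1O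
A7 | alternative 3 | 4-[5-(3-hydroxypropyl)-7-methoxy-1-benzofuran-2-yl]-2-methoxyphenol | COc1cc(-c2cc3cc(CCCO)cc(OC)c3o2)ccc1O
A8 | alternative 3 | 4-benzyl-3-{[(2S,3S)-2-(4-hydroxy-3-methoxyphenyl)-5-[5-(3-hydroxypropyl)-7-methoxy-1-benzofuran-2-yl]-7-methoxy-2,3-dihydro-1-benzofuran-3-yl]carbonyl}-1,3-oxazolidin-2-one | COc1cc([C@H]2Oc3c(OC)cc(-c4cc5cc(CCCO)cc(OC)c5o4)cc3[C@@H]2C(=O)N6C(=O)OCC6Cc7ccccc7)ccc1O
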